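The constant I want first is how fast substrate clears per unit of free catalyst, since a ledger of the substrate opens with what is left.

| setting | Sunday's | Wednesday's | Thursday's | winter | summer | autumn |
|---|---|---|---|---|---|---|
| substrate | 5 mM | 20 mM | 10 mM | 10 mM | 10 mM | 10 mM |
| free catalyst | 5 mol% | 5 mol% | 10 mol% | 5 mol% | 5 mol% | 5 mol% |
| temperature | 15 °C | 40 °C | 15 °C | 40 °C | 20 °C | 60 °C |
| remark | run made earlier | run made earlier | run made earlier |  |  |  |
| time |  |  |  | 4.0 h | 4.0 h | 4.0 h |

| run | time / h | target / % |
|---|---|---|
| Sunday's | 1.50 | 39.3 |
| Sunday's | 5.00 | 72.4 |
| Sunday's | 8.00 | 75.8 |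
| Sunday's | 15.0 | 74.5 |
| Wednesday's | 1.00 | 72.3 |
| Wednesday's | 2.00 | 71.2 |
| Wednesday's | 3.00 | 72.5 |
| Wednesday's | 4.00 | 73.0 |
| Thursday's | 3.00 | 82.6 |
| Thursday's | 6.00 | 75.8 |
| Thursday's | 10.0 | 72.4 |
| Thursday's | 15.0 | 71.2 |

(scatter of a reading: 1 percentage point)

1. the flask that comes out highest in amount of target, in percent of the substrate charged, or "all alike" when all lie within 1.5 percentage points (winter / summer / autumn / all alike)
2. target at the end, in percent of the substrate charged, winter
3. target at the end, in percent of the substrate charged, summer
4. target at the end, in percent of the substrate charged, autumn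



I keep the books on substrate, the limiting reagent, in percent of its charge. I take the steps after substrate meets free catalyst as settled and hold c(free catalyst) at its charged value, so substrate falls pseudo-first-order. Sunday's first reading, 39.3% of target at 1.50 h with c(free catalyst) at 0.250 mM, gives the clearing constant 1.33 /mM/h, the rate at which substrate falls per unit of c(free catalyst). It is a reading and a low estimate, since substrate gone is at least the target formed.

The first entry for summer, with c(free catalyst) at 0.500 mM over 4.0 h, is substrate left: 6.98%. I take this as an upper estimate while the catalyst lasts, since the constant was read at 15 °C and summer stands warmer at 20 °C. The second entry comes from Thursday's run. At 3.00 h it shows 82.6% of target and the constant leaves 1.84% of substrate, so I reckon that 15.6% stands in forms I cannot read. I lend summer that entry, and its books close with 77.5% of target. Wednesday's run holds between 71.2% and 73.0%, so I put winter there, less than summer. For autumn no run stands at that temperature, and I leave its ledger open.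

The forecast also names summer, with 72% for winter, 79% for summer and 72% for autumn, reasoning that “this looks like a nearly temperature-independent equilibrium”. Its summer stands higher than mine.

The flasks give 71.4% for winter, 76.7% for summer and 65.8% for autumn, so summer is highest and the forecast's autumn is 6.2 percentage points too high. Autumn ends with 13.1% of its substrate left and 100% of its catalyst spent, and its target is still 65.8% at 40.0 h. The clearing constant, reckoned with c(free catalyst) held at its charged value, gives 6.98% for autumn's charge and time, and autumn holds more substrate than that.

    free catalyst + target → spent catalyst (k = 0.0129 /M/s, Ea = 69.0 kJ/mol)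
    target ⇌ isomer of the product (K = 0.270, k = 3.42 × 10⁻⁵ /s, Ea = 94.0 kJ/mol, ΔH = −2.00 kJ/mol)
    catalyst intermediate A → catalyst intermediate B (k = 0.366 /s, Ea = 80.0 kJ/mol)
    substrate + free catalyst → catalyst intermediate A (k = 0.773 /M/s, Ea = 45.0 kJ/mol)
    catalyst intermediate B → free catalyst + target (k = 0.0103 /s, Ea = 73.0 kJ/mol)
    (constants at 20 °C)

Take the flask like summer but with 4.0 mM of substrate at the same loading: c(free catalyst) is 0.200 mM, and the constant leaves 34.5% of substrate at 4.0 h. The computed flask holds less substrate than that upper estimate, 18%, with 68.4% of target.

All runs were computed with constants of no real substance, and the scatter is random.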